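## Retrosynthetic overview

1. The target comes from fluoride desilylation after a late Heck coupling. The partners are a core enal carrying a buta-1,3-dien-2-yl group on ring A and a (Z)-iodoallyl acetate made from homoprenyl bromide and propargyl alcohol.
2. The Z-enal comes from oxidative 1,3-transposition of an isopropenyl carbinol. The 1-OH and the primary OH come from one hydride reduction of a 2-dienyl ketone/δ-lactone. The C2–dienyl bond comes from palladium α-alkenylation of a silyl enol ether with chloroprene.
3. Key disconnection: the spiro centre and ring A come from a 1,2-shift ring expansion (cyclobutanol to cyclopentanone) onto C3 of a 4-silyloxy-4-methylcyclohexenone. The enol silane that results is captured by methyl acrylate to give the C6 arm.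
4. The rearrangement substrate comes from 2-iodocyclohexenone, Me2Zn (asymmetric 1,2-addition), cyclobutanone, iPr2SiCl2 and an allylic oxidation.
5. Ring order: ring B is bought, the cyclobutane is attached, and ring A forms in the expansion. The silinane and lactone rings are temporary.

Assumption: spiro compounds use spiro[4.5]decane numbering (C1 carbonyl/carbinol, C2 side-chain carbon, C5 spiro, C6 carbon with the three-carbon arm, C7, C10 methyl carbinol); ring A is five-membered and ring B six-membered; all seven starting materials are taken as catalogue items; the ligand antipode of step 1 is chosen to give the S alcohol.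

## Route

Step 1
Reactants: 1 2-iodocyclohex-2-en-1-one
Product: 2 (S)-2-iodo-1-methylcyclohex-2-en-1-ol
Conditions: Me2Zn (2 equiv), Ti(OiPr)4 (1.2 equiv), trans-cyclohexane-1,2-diamine bis(camphorsulfonamide) diol ligand (10 mol %), toluene/hexanes, rt; aq NH4Cl
Reagents that add atoms: dimethylzinc C[Zn]C
Why: Titanium-mediated catalytic asymmetric 1,2-addition of a dialkylzinc to a 2-substituted cyclic enone, in which the large 2-iodo group differentiates the two carbonyl flanks so that methyl is delivered to one face and sets the future C10 carbinol as S.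

Step 2
Reactants: 2 (S)-2-iodo-1-methylcyclohex-2-en-1-ol; 3 cyclobutanone
Product: 6 diisopropylsilylene ether (1,3-dioxa-2-silinane over both tertiary oxygens) of (S)-2-(1-hydroxycyclobutyl)-1-methylcyclohex-2-en-1-ol, via dilithio alkoxide 4 (not isolated), via dilithium dialkoxide 5 (not isolated)
Conditions: n-BuLi (1.05 equiv) then t-BuLi (2.1 equiv), Et2O, −78 °C; 3; iPr2SiCl2, −78 °C → rt
Reagents that add atoms: dichlorodiisopropylsilane CC(C)[Si](Cl)(Cl)C(C)C
Why: Iodine–lithium exchange on the lithium alkoxide, 1,2-addition of the vinyllithium to strained cyclobutanone and closure of the 1,3-dialkoxide on silicon (silylene acetal formation) create no new stereocentre and leave the carbinol untouched.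

Step 3
Reactants: 6 diisopropylsilylene ether of (S)-2-(1-hydroxycyclobutyl)-1-methylcyclohex-2-en-1-ol
Product: 7 diisopropylsilylene ether of (S)-4-hydroxy-3-(1-hydroxycyclobutyl)-4-methylcyclohex-2-en-1-one
Conditions: Rh2(cap)4 (cap = caprolactamate, 1 mol %), t-BuOOH (5 equiv, decane), K2CO3, CH2Cl2, rt
Reagents that add atoms: tert-butyl hydroperoxide CC(C)(C)OO
Why: Dirhodium-catalysed radical allylic oxidation can only strike the single allylic methylene because the other two allylic carbons are quaternary, so the enone forms regiospecifically and no stereocentre is touched.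

Step 4
Reactants: 7 diisopropylsilylene ether of (S)-4-hydroxy-3-(1-hydroxycyclobutyl)-4-methylcyclohex-2-en-1-one; 8 methyl acrylate
Product: 11 methyl 3-[(5R,6S,10S)-10-methyl-7-oxo-1,10-(diisopropylsilanediyldioxy)spiro[4.5]dec-1-en-6-yl]propanoate (cyclic silyl enol ether; C1 branch 10-O and C6 arm on one face of ring B), via silyl enol ether 9 (not isolated), via ketene silyl acetal 10 (not isolated)
Conditions: TMSNTf2 (1.1 equiv), 2,6-di-tert-butylpyridine (0.2 equiv), CH2Cl2, −78 → −30 °C; 8 (3 equiv), −78 → −20 °C; Et3N (3 equiv), → rt; aq NaHCO3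
Reagents that add atoms: none
Why: Proposed new method: a silicon-tethered silyl-transfer vinylogous semipinacol ring expansion with in-flask Mukaiyama–Michael capture, in which O-silylation of the enone makes its C3 an acceptor, the chair dioxasilinane holds both C–O bonds on one face so that only the cyclobutane C–C bond on the opposite face is parallel to the acceptor p-orbital and migrates (cyclobutanol to cyclopentanone with about 20 kcal/mol strain release, spiro centre set anti to the 10-oxygen), the regiodefined trimethylsilyl enol ether then adds to methyl acrylate axially and anti to the new axial ring A methylene, meeting the 10-oxygen rather than the 10-methyl in the 1,3-diaxial position (sets C6), and Et3N lets the freed silyl triflimide arm close on the new ketone as a cyclic enol silane; the closest known reactions are the amine/acid-catalysed vinylogous alpha-ketol rearrangement of 3-(1-hydroxycyclobutyl)enones, the silyl triflate-promoted semipinacol rearrangement of epoxy silyl ethers and the triflimide-catalysed Mukaiyama–Michael reaction.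

Step 5
Reactants: 11 cyclic silyl enol ether keto ester; 12 isopropenylmagnesium bromide
Product: 14 (5R,6S,7R,10S) δ-lactone (7-isopropenyl; 7-O acylated by the C6 propanoyl arm; 1,10-silanediyldioxy enol ether retained), via magnesium alkoxide 13 (not isolated)
Conditions: 12 (1.3 equiv), LaCl3·2LiCl (1 equiv), THF, −78 °C → rt; pH 7 buffer
Reagents that add atoms: none
Why: Lanthanide-assisted Grignard 1,2-addition to the only free ketone from the equatorial side away from the axial ring A branch gives the tertiary allylic alkoxide cis to the ester arm, which lactonises and so masks carbinol and acid together, this C7 centre being erased later.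

Step 6
Reactants: 14 (5R,6S,7R,10S) δ-lactone cyclic silyl enol ether; 15 chloroprene (2-chlorobuta-1,3-diene)
Product: 18 (2S,5R,6S,7R,10S)-2-(buta-1,3-dien-2-yl)-10-hydroxy-7-isopropenyl-10-methyl-1-oxospiro[4.5]decane 7,6-δ-lactone, via tin enolate 16 (not isolated), via fluorosilyl ether 17 (not isolated)
Conditions: 15 (3 equiv, BHT), Pd2(dba)3 (2.5 mol %), P(t-Bu)3 (10 mol %), Bu3SnF (1.3 equiv), toluene, 60 °C; then HF·pyridine, THF, 0 °C
Reagents that add atoms: none
Why: Palladium-catalysed α-alkenylation of a ketone through its tributyltin enolate (Kosugi–Migita/Kuwajima–Urabe type, fluoride opening the enol Si–O bond) transfers the dien-2-yl group to the enolate face away from the bulky fluorodiisopropylsilyloxy-bearing C10 branch under non-basic conditions, which sets C2 as S without epimerisation or conjugation.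

Step 7
Reactants: 18 2-dienyl hydroxy keto lactone
Product: 19 (1R,2S,5S,6S,7R,10S)-2-(buta-1,3-dien-2-yl)-6-(3-hydroxypropyl)-10-methyl-7-(prop-1-en-2-yl)spiro[4.5]decane-1,7,10-triol
Conditions: LiAlH4 (4 equiv), THF, −78 → 0 °C; aq KNaC4H4O6
Reagents that add atoms: none
Why: Hydroxyl-directed hydride reduction, in which the free 10-OH first forms an alkoxyaluminate that delivers hydride to C1 from its own face, which is also the face anti to the C2 dienyl group, gives the 1,2-cis carbinol (1R) while the same reagent reduces the lactone to the primary alcohol and the tertiary allylic alcohol.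

Step 8
Reactants: 19 tetraol
Product: 20 1-O,3'-O-bis(triethylsilyl) ether of 19 (both tertiary hydroxyls free)
Conditions: TESOTf (2.2 equiv), 2,6-lutidine, CH2Cl2, −78 °C
Reagents that add atoms: triethylsilyl trifluoromethanesulfonate CC[Si](CC)(CC)OS(=O)(=O)C(F)(F)F
Why: Rate-controlled silylation (primary then secondary much faster than tertiary at −78 °C) protects exactly the two oxidisable alcohols and changes no stereocentre.

Step 9
Reactants: 20 bis(triethylsilyl) ether diol
Product: 21 (2Z)-2-[(1R,2S,5S,6R,10S)-2-(buta-1,3-dien-2-yl)-10-hydroxy-10-methyl-1-(triethylsilyloxy)-6-(3-triethylsilyloxypropyl)spiro[4.5]decan-7-ylidene]propanal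
Conditions: pyridinium chlorochromate [C5H5NH][CrO3Cl] (3 equiv), NaOAc, 4 Å sieves, CH2Cl2, rt
Reagents that add atoms: pyridinium chlorochromate [O-][Cr](=O)(=O)Cl.c1cc[nH+]cc1
Why: Babler–Dauben oxidative 1,3-transposition, in which the tertiary allylic chromate shifts through a chair-like [3,3] array with the isopropenyl methyl turned toward the unhindered C8 methylene and the =CH2 terminus toward the congested C6 flank, so oxygen arrives cis to C6 and oxidation of the primary chromate fixes the Z-enal while the silyl ethers and the 10-OH are inert.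

Step 10
Reactants: 22 5-bromo-2-methylpent-2-ene; 23 prop-2-yn-1-ol
Product: 26 (Z)-2-(iodomethylidene)-6-methylhept-5-en-1-ol, via homoprenyl Grignard 24 (not isolated), via vinylmagnesium alkoxide 25 (not isolated)
Conditions: Mg, THF; 23 (0.4 equiv), CuI (10 mol %), Et2O/THF, 0 °C → rt; I2, −40 → 0 °C
Reagents that add atoms: iodine II
Why: Copper-catalysed anti-carbomagnesiation of the propargylic alkoxide places the homoprenyl group on the internal carbon and magnesium on the terminal carbon cis to CH2O in a five-membered chelate, and iodinolysis with retention fixes the Z-iodoalkene.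

Step 11
Reactants: 26 (Z)-2-(iodomethylidene)-6-methylhept-5-en-1-ol
Product: 27 (Z)-2-(iodomethylidene)-6-methylhept-5-en-1-yl acetate
Conditions: Ac2O, pyridine, DMAP, CH2Cl2, 0 °C → rt
Reagents that add atoms: acetic anhydride CC(=O)OC(C)=O
Why: DMAP-catalysed acetylation of the primary allylic alcohol leaves the alkene geometry untouched.

Step 12
Reactants: 21 core dienyl enal; 27 (Z)-iodoallyl acetate
Product: 28 1-O,3'-O-bis(triethylsilyl) ether of the target (new disubstituted alkene E; trisubstituted alkene Z retained)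
Conditions: Pd(OAc)2 (10 mol %), Ag2CO3 (1 equiv), DMF, rt → 40 °C, dark
Reagents that add atoms: none
Why: Ligand-free silver-assisted Heck alkenylation, in which the alkenylpalladium from 27 (geometry retained) inserts at the free CH2 terminus of the monosubstituted vinyl group of the 2-substituted diene and syn β-hydride elimination gives the E-alkene, silver carbonate removing iodide so that zerovalent palladium does not linger to ionise the allylic acetate.

Step 13
Reactants: 28 bis(triethylsilyl) ether of the target
Product: 29 CNP0205332.1 (1R,2S,5S,6R,10S; Z-enal; E,Z-triene acetate)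
Conditions: HF·pyridine, pyridine, THF, 0 °C
Reagents that add atoms: none
Why: Buffered fluoride cleavage of the two triethylsilyl ethers spares the allylic acetate, the enal and the triene and touches no stereocentre.

## Compound list

1 | 2-iodocyclohex-2-en-1-one | O=C1CCCC=C1I | starting material
2 | (S)-2-iodo-1-methylcyclohex-2-en-1-ol | C[C@]1(O)CCCC=C1I | intermediate
3 | cyclobutanone | O=C1CCC1 | starting material
4 | lithium (S)-2-lithio-1-methylcyclohex-2-en-1-olate | C[C@]1(O[Li])CCCC=C1[Li] | intermediate
5 | dilithium dialkoxide of (S)-2-(1-hydroxycyclobutyl)-1-methylcyclohex-2-en-1-ol | C[C@]1(O[Li])CCCC=C1C1(O[Li])CCC1 | intermediate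
6 | diisopropylsilylene ether of (S)-2-(1-hydroxycyclobutyl)-1-methylcyclohex-2-en-1-ol | C[C@]12CCCC=C1C1(CCC1)O[Si](C(C)C)(C(C)C)O2 | intermediate
7 | diisopropylsilylene ether of (S)-4-hydroxy-3-(1-hydroxycyclobutyl)-4-methylcyclohex-2-en-1-one | C[C@]12CCC(=O)C=C1C1(CCC1)O[Si](C(C)C)(C(C)C)O2 | intermediate
8 | methyl acrylate | C=CC(=O)OC | starting material
9 | (5R,10S)-10-methyl-7-(trimethylsilyloxy)-10-[diisopropyl(triflimido)silyloxy]spiro[4.5]dec-6-en-1-one | C[Si](C)(C)OC1=C[C@]2(CCCC2=O)[C@@](C)(O[Si](C(C)C)(C(C)C)N(S(=O)(=O)C(F)(F)F)S(=O)(=O)C(F)(F)F)CC1 | intermediate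
10 | (5R,6S,10S) ketene silyl acetal of the Michael adduct (1,7-dione, 10-O-silyl triflimide) | COC(O[Si](C)(C)C)=CC[C@@H]1C(=O)CC[C@](C)(O[Si](C(C)C)(C(C)C)N(S(=O)(=O)C(F)(F)F)S(=O)(=O)C(F)(F)F)[C@@]12CCCC2=O | intermediate
11 | methyl 3-[(5R,6S,10S)-10-methyl-7-oxo-1,10-(diisopropylsilanediyldioxy)spiro[4.5]dec-1-en-6-yl]propanoate | COC(=O)CC[C@@H]1C(=O)CC[C@]2(C)O[Si](C(C)C)(C(C)C)OC3=CCC[C@@]123 | intermediate
12 | isopropenylmagnesium bromide | C=C(C)[Mg]Br | starting material
13 | bromomagnesium (7R)-alkoxide from addition of 12 to 11 | COC(=O)CC[C@@H]1[C@@](O[Mg]Br)(C(C)=C)CC[C@]2(C)O[Si](C(C)C)(C(C)C)OC3=CCC[C@@]123 | intermediate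
14 | (5R,6S,7R,10S) δ-lactone with cyclic silyl enol ether | O=C1CC[C@@H]2[C@@](O1)(C(C)=C)CC[C@]3(C)O[Si](C(C)C)(C(C)C)OC4=CCC[C@@]234 | intermediate
15 | chloroprene | C=CC(Cl)=C | starting material
16 | tributyltin enolate, 10-O-fluorodiisopropylsilyl ether | CCCC[Sn](CCCC)(CCCC)OC1=CCC[C@]12[C@@H]3CCC(=O)O[C@]3(C(C)=C)CC[C@]2(C)O[Si](F)(C(C)C)C(C)C | intermediate
17 | 2-dienyl ketone, 10-O-fluorodiisopropylsilyl ether | C=CC(=C)[C@@H]1CC[C@]2([C@@H]3CCC(=O)O[C@]3(C(C)=C)CC[C@]2(C)O[Si](F)(C(C)C)C(C)C)C1=O | intermediate
18 | (2S,5R,6S,7R,10S)-2-(buta-1,3-dien-2-yl)-10-hydroxy-7-isopropenyl-10-methyl-1-oxospiro[4.5]decane 7,6-δ-lactone | C=CC(=C)[C@@H]1CC[C@]2([C@@H]3CCC(=O)O[C@]3(C(C)=C)CC[C@]2(C)O)C1=O | intermediate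
19 | (1R,2S,5S,6S,7R,10S)-2-(buta-1,3-dien-2-yl)-6-(3-hydroxypropyl)-10-methyl-7-(prop-1-en-2-yl)spiro[4.5]decane-1,7,10-triol | C=CC(=C)[C@@H]1CC[C@]2([C@H](CCCO)[C@@](O)(C(C)=C)CC[C@]2(C)O)[C@@H]1O | intermediate
20 | 1-O,3'-O-bis(triethylsilyl) ether of 19 | C=CC(=C)[C@@H]1CC[C@]2([C@H](CCCO[Si](CC)(CC)CC)[C@@](O)(C(C)=C)CC[C@]2(C)O)[C@@H]1O[Si](CC)(CC)CC | intermediate
21 | (2Z)-2-[(1R,2S,5S,6R,10S)-2-(buta-1,3-dien-2-yl)-10-hydroxy-10-methyl-1-(triethylsilyloxy)-6-(3-triethylsilyloxypropyl)spiro[4.5]decan-7-ylidene]propanal | C=CC(=C)[C@@H]1CC[C@]2([C@H](CCCO[Si](CC)(CC)CC)/C(=C(/C)C=O)CC[C@]2(C)O)[C@@H]1O[Si](CC)(CC)CC | intermediate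
22 | 5-bromo-2-methylpent-2-ene | CC(C)=CCCBr | starting material
23 | prop-2-yn-1-ol | C#CCO | starting material
24 | (4-methylpent-3-en-1-yl)magnesium bromide | CC(C)=CCC[Mg]Br | intermediate
25 | (Z)-vinylmagnesium bromide alkoxide from carbomagnesiation | Br[Mg]/C=C(/CCC=C(C)C)CO[Mg]Br | intermediate
26 | (Z)-2-(iodomethylidene)-6-methylhept-5-en-1-ol | I/C=C(/CCC=C(C)C)CO | intermediate
27 | (Z)-2-(iodomethylidene)-6-methylhept-5-en-1-yl acetate | I/C=C(/CCC=C(C)C)COC(C)=O | intermediate
28 | 1-O,3'-O-bis(triethylsilyl) ether of the target | C=C(/C=C/C=C(/CCC=C(C)C)COC(C)=O)[C@@H]1CC[C@]2([C@H](CCCO[Si](CC)(CC)CC)/C(=C(/C)C=O)CC[C@]2(C)O)[C@@H]1O[Si](CC)(CC)CC | intermediate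
29 | CNP0205332.1 | C=C(/C=C/C=C(/CCC=C(C)C)COC(C)=O)[C@@H]1CC[C@]2([C@H](CCCO)/C(=C(/C)C=O)CC[C@]2(C)O)[C@@H]1O | target

## Step count and risk

Total steps: 13. Longest linear sequence: 11 (steps 1–9, 12, 13).

**Step 4 (the proposed new step).** It can fail in three ways. The tether may not gate the migrating bond, methyl may migrate in competition, or the hindered enol silane may not add to the acrylate.

The fallback sets out from 7 and comes back at 11, and it uses only known reactions:
- HF·pyridine frees the diol enone F1.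
- The known primary-amine/acid-catalysed vinylogous α-ketol rearrangement (9-amino-9-deoxy-epi-cinchona amine, N-Boc-phenylglycine) expands it to the spiro diketone ketol F2. The catalyst antipode and the internal hydrogen bond fix the spiro centre.
- Acryloyl chloride, Et3N and DMAP give the tertiary acrylate F3.
- Cs2CO3 closes a tethered intramolecular Michael addition, which can reach only C6 and only from the face of the 10-oxygen. This gives the bridged lactone F4.
- K2CO3 in MeOH at 0 °C opens it to the hydroxy diketo ester F5.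
- iPr2Si(OTf)2 and Et3N close the cyclic enol silane 11.

**Step 6.** The risks are slow oxidative addition or polymerisation of chloroprene, drift of the β,γ-enone into conjugation, and the C2 configuration.

The fallback sets out from 14 and comes back at 18:
- Saegusa–Ito dehydrogenation with Pd(OAc)2, followed by HF·pyridine, gives the cyclopentenone F6.
- I2 and pyridine give the 2-iodoenone F7.
- Stille coupling with tributyl(buta-1,3-dien-2-yl)stannane (Pd2(dba)3, AsPh3, CuI) gives the 2-dienyl enone F8.
- Conjugate reduction with [(Ph3P)CuH]6 returns 18. The enolate is protonated at C2 from the face of the free 10-OH.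

**Step 9.** The risks are the E/Z ratio of the tetrasubstituted enal and loss of the primary triethylsilyl ether.

The fallback sets out from 20 and comes back at 21:
- Ph3SiOReO3 catalyses a redox-neutral, reversible 1,3-transposition to the primary allylic alcohol F9.
- The isomers are separated, and the unwanted one is returned to the same rhenium equilibration.
- MnO2, which oxidises only the allylic alcohol, converts F9 to 21.

## Further compounds

F1 | step 4 | (S)-4-hydroxy-3-(1-hydroxycyclobutyl)-4-methylcyclohex-2-en-1-one | C[C@]1(O)CCC(=O)C=C1C1(O)CCC1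
F2 | step 4 | (5R,10S)-10-hydroxy-10-methylspiro[4.5]decane-1,7-dione | O=C1CCC[C@]12CC(=O)CC[C@]2(C)O
F3 | step 4 | (5R,10S)-10-methyl-1,7-dioxospiro[4.5]decan-10-yl acrylate | O=C1CCC[C@]12CC(=O)CC[C@]2(C)OC(=O)C=C
F4 | step 4 | bridged seven-membered lactone joining C6 and the 10-oxygen | O=C1CCC[C@]12[C@@H]3CCC(=O)O[C@@]2(C)CCC3=O
F5 | step 4 | methyl 3-[(5R,6S,10S)-10-hydroxy-10-methyl-1,7-dioxospiro[4.5]decan-6-yl]propanoate | O=C1CCC[C@]12[C@H](CCC(=O)OC)C(=O)CC[C@]2(C)O
F6 | step 6 | 2,3-didehydro (cyclopent-2-enone) hydroxy lactone | O=C1C=CC[C@]12[C@@H]3CCC(=O)O[C@]3(C(C)=C)CC[C@]2(C)O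
F7 | step 6 | 2-iodocyclopent-2-enone hydroxy lactone | O=C1C(I)=CC[C@]12[C@@H]3CCC(=O)O[C@]3(C(C)=C)CC[C@]2(C)O
F8 | step 6 | 2-(buta-1,3-dien-2-yl)cyclopent-2-enone hydroxy lactone | O=C1C(C(=C)C=C)=CC[C@]12[C@@H]3CCC(=O)O[C@]3(C(C)=C)CC[C@]2(C)O
F9 | step 9 | (2Z)-2-(spirodecan-7-ylidene)propan-1-ol corresponding to 21 | C=CC(=C)[C@@H]1CC[C@]2([C@H](CCCO[Si](CC)(CC)CC)/C(=C(/C)CO)CC[C@]2(C)O)[C@@H]1O[Si](CC)(CC)CC
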